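**Plan**

- Retrosynthesis: the C3–O acyl bond is cut first (cis alcohol 18 + acid 25); the isopropenyl group goes back to a C2 methyl ester (two C–CH3 bonds); C3–O goes back to C3–B; removal of C3–B and C2–H leads to the flat benzofuran 6, whose O1–C2 and C2–C3 bonds come from 1 and 2.
- Forward: ring B (the furan) is closed onto ring A (the benzene ring) in step 1 as an aromatic benzofuran and dearomatised in step 3; the ester then becomes the isopropenyl group, and the side-chain acid, made from crotonaldehyde, is joined last.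
- Enabling feature: C2 and C3 are the only sp3 atoms of ring B and map onto the C2=C3 bond of an achiral benzofuran-2-carboxylate, whose ester carbon becomes the central carbon of the isopropenyl group.
- Stereochemistry: C3 comes from the chiral bisphosphine–copper boryl addition and C2 from protonation of the copper enolate anti to boron (cis). Boron is exchanged for oxygen with retention, and Mitsunobu inversion at C3 gives the trans (2R,3S) ester.
- The Z-alkene of the acid comes from (E)-crotonaldehyde by α-iodination (iodine cis to methyl) and stereoretentive I→Li→CO2H exchange.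

Key step: step 3

Assumption: the (R,R) ligand is taken to deliver boron to the C3 face that gives 3R; if the sense is opposite, the (S,S) ligand is used with nothing else changed.
Assumption: 5-acetylsalicylaldehyde 1 is purchased (otherwise it is one Duff formylation from 4-hydroxyacetophenone).

**Route**

Step 1
Reactants: 1 5-acetylsalicylaldehyde; 2 methyl bromoacetate
Product: 5 methyl 5-acetylbenzofuran-2-carboxylate, via methyl 2-(4-acetyl-2-formylphenoxy)acetate 3 (not isolated), via methyl 5-acetyl-3-hydroxy-2,3-dihydrobenzofuran-2-carboxylate 4 (not isolated)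
Conditions: K2CO3, DMF, 90 °C
Reagents that add atoms: none
Why: Williamson etherification of the phenoxide followed by intramolecular aldol condensation (5-exo-trig attack of the ester enolate on the aldehyde, then dehydration driven by aromatisation), a Rap–Stoermer-type benzofuran synthesis that creates no stereocentre.

Step 2
Reactants: 5 methyl 5-acetylbenzofuran-2-carboxylate
Product: 6 methyl 5-(2-methyl-1,3-dioxolan-2-yl)benzofuran-2-carboxylate
Conditions: (TMSOCH2)2, TMSOTf (5 mol%), CH2Cl2, −78 → 0 °C; pyridine quench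
Reagents that add atoms: 1,2-bis(trimethylsilyloxy)ethane, C[Si](C)(C)OCCO[Si](C)(C)C
Why: Noyori ketalisation masks the aryl ketone, which would otherwise consume copper boryl in step 3 and MeMgBr in step 6, under aprotic conditions that should leave the methyl ester untransesterified.

Step 3
Reactants: 6 methyl 5-(2-methyl-1,3-dioxolan-2-yl)benzofuran-2-carboxylate; 7 bis(pinacolato)diboron
Product: 9 methyl (2S,3R)-5-(2-methyl-1,3-dioxolan-2-yl)-3-(4,4,5,5-tetramethyl-1,3,2-dioxaborolan-2-yl)-2,3-dihydrobenzofuran-2-carboxylate, via copper enolate 8 (not isolated)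
Conditions: CuCl (5 mol%), (R,R)-QuinoxP* [(R,R)-2,3-bis(tert-butylmethylphosphino)quinoxaline] (5.5 mol%), NaOtBu (10 mol%), tBuOH (2 equiv), THF, −20 → 0 °C
Reagents that add atoms: bis(pinacolato)diboron (compound 7), CC1(C)OB(OC1(C)C)B1OC(C)(C)C(C)(C)O1
Why: Proposed new method: CuCl, NaOtBu and the bisphosphine give LCuOtBu (monovalent copper), which exchanges with 7 to LCu–Bpin; this adds syn across the acrylate-like C2=C3 bond of 6 with boron at the β-carbon C3, and the copper enolate 8 is protonated at C2 by tBuOH, which returns LCuOtBu. The closest known reaction type is the copper-catalysed enantioselective borylative dearomatisation–protonation of N-acyl indole-2-carboxylates, and the furan ring of a benzofuran has less aromatic stabilisation to lose than the pyrrole ring of an indole. No ring is closed and no skeletal bond is formed. C3 (R) is set by the chiral ligand in the enantio-determining borylcupration, and C2 (S) by the substrate, the bulky proton donor approaching the planar enolate anti to the new C3–Bpin group, which should give the cis ester. The step needs β-regioselectivity (secured by the C2 ester, which also stabilises the enolate) and chemoselectivity over the ketone (secured by the dioxolane). It also needs kinetic protonation without C2 epimerisation or β-aryloxy elimination, which is favoured by catalytic alkoxide, low temperature and an endocyclic C2–O1 bond that cannot align with the exocyclic C3–B bond.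

Step 4
Reactants: 9 methyl (2S,3R)-5-(2-methyl-1,3-dioxolan-2-yl)-3-(4,4,5,5-tetramethyl-1,3,2-dioxaborolan-2-yl)-2,3-dihydrobenzofuran-2-carboxylate
Product: 11 methyl (2S,3R)-3-hydroxy-5-(2-methyl-1,3-dioxolan-2-yl)-2,3-dihydrobenzofuran-2-carboxylate, via borate ester 10 (not isolated)
Conditions: NaBO3·4H2O, THF/H2O (1:1), 0 °C → rt
Reagents that add atoms: sodium perborate tetrahydrate, [Na+].[O-]OB=O.O.O.O.O
Why: Boronate oxidation, in which the peroxide adds to boron and C3 migrates from B to O with retention, so the cis relationship is kept, while the weakly basic perborate should avoid E1cB dehydration of the β-hydroxy ester.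

Step 5
Reactants: 11 methyl (2S,3R)-3-hydroxy-5-(2-methyl-1,3-dioxolan-2-yl)-2,3-dihydrobenzofuran-2-carboxylate
Product: 12 methyl (2S,3R)-5-(2-methyl-1,3-dioxolan-2-yl)-3-(triethylsilyloxy)-2,3-dihydrobenzofuran-2-carboxylate
Conditions: TESCl, imidazole, DMF, 0 °C → rt
Reagents that add atoms: chlorotriethylsilane, CC[Si](Cl)(CC)CC
Why: Imidazole-mediated silyl ether formation, too weakly basic to epimerise C2 or to eliminate, protects the C3 hydroxyl for the Grignard and dehydration steps.

Step 6
Reactants: 12 methyl (2S,3R)-5-(2-methyl-1,3-dioxolan-2-yl)-3-(triethylsilyloxy)-2,3-dihydrobenzofuran-2-carboxylate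
Product: 14 2-[(2S,3R)-5-(2-methyl-1,3-dioxolan-2-yl)-3-(triethylsilyloxy)-2,3-dihydrobenzofuran-2-yl]propan-2-ol, via methyl ketone 13 (not isolated)
Conditions: MeMgBr (4 equiv), anhydrous CeCl3 (4 equiv), THF, −78 → 0 °C; aq NH4Cl
Reagents that add atoms: methylmagnesium bromide, C[Mg]Br
Why: Double 1,2-addition of a methylcerium nucleophile to the ester through ketone 13 (organocerium-modified Grignard addition), whose low basicity should suppress enolisation at C2 and so preserve that stereocentre.

Step 7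
Reactants: 14 2-[(2S,3R)-5-(2-methyl-1,3-dioxolan-2-yl)-3-(triethylsilyloxy)-2,3-dihydrobenzofuran-2-yl]propan-2-ol
Product: 16 triethyl{[(2R,3R)-5-(2-methyl-1,3-dioxolan-2-yl)-2-(prop-1-en-2-yl)-2,3-dihydrobenzofuran-3-yl]oxy}silane, via tertiary mesylate 15 (not isolated)
Conditions: MsCl, Et3N, CH2Cl2, 0 °C → rt
Reagents that add atoms: none
Why: Sulfonylation of the tertiary alcohol and E2 elimination, in which the six unhindered methyl hydrogens should be removed in preference to the single C2–H, which is flanked by the ring oxygen and the silyloxy-bearing C3, giving the isopropenyl group as in the usual carbinol dehydration of tremetone-type compounds.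

Step 8
Reactants: 16 triethyl{[(2R,3R)-5-(2-methyl-1,3-dioxolan-2-yl)-2-(prop-1-en-2-yl)-2,3-dihydrobenzofuran-3-yl]oxy}silane
Product: 18 1-[(2R,3R)-3-hydroxy-2-(prop-1-en-2-yl)-2,3-dihydrobenzofuran-5-yl]ethanone, via ketone silyl ether 17 (not isolated)
Conditions: 1 M aq HCl, THF, 0 °C → rt
Reagents that add atoms: water, O
Why: Acid hydrolysis removes the dioxolane first (its oxocarbenium ion is stabilised by the para ring oxygen) and then the triethylsilyl ether, and the acetyl group thus released deactivates the ring against ionisation of the benzylic alcohol.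

Step 9
Reactants: 19 (E)-but-2-enal (crotonaldehyde)
Product: 20 (Z)-2-iodobut-2-enal
Conditions: I2, K2CO3, DMAP (20 mol%), THF/H2O (1:1), rt
Reagents that add atoms: iodine, II
Why: α-Iodination of an enal by a Baylis–Hillman-type sequence (conjugate addition of DMAP, iodination of the enolate, E1cB loss of DMAP), which should return the isomer with methyl trans to the formyl group and hence cis to iodine.

Step 10
Reactants: 20 (Z)-2-iodobut-2-enal
Product: 21 (Z)-2-iodobut-2-en-1-ol
Conditions: NaBH4, MeOH, 0 °C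
Reagents that add atoms: none
Why: Borohydride 1,2-reduction of the aldehyde, which leaves the alkene geometry and the C–I bond untouched.

Step 11
Reactants: 21 (Z)-2-iodobut-2-en-1-ol
Product: 23 (Z)-2-(hydroxymethyl)but-2-enoic acid, via lithium (E)-2-lithiobut-2-en-1-olate 22 (not isolated)
Conditions: t-BuLi (3.1 equiv), Et2O, −78 °C; CO2 (gas); aq HCl
Reagents that add atoms: carbon dioxide, O=C=O
Why: Deprotonation of the hydroxyl and iodine–lithium exchange with retention give a configurationally stable alkenyllithium (lithium cis to methyl), whose carboxylation places the carboxyl group cis to the methyl group.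

Step 12
Reactants: 23 (Z)-2-(hydroxymethyl)but-2-enoic acid
Product: 25 (Z)-2-(acetoxymethyl)but-2-enoic acid, via mixed acetic anhydride 24 (not isolated)
Conditions: Ac2O, pyridine, 0 °C → rt; then H2O/THF
Reagents that add atoms: acetic anhydride, CC(=O)OC(C)=O
Why: O-Acetylation of the primary alcohol, with the mixed anhydride formed alongside hydrolysed in the aqueous stir and no nucleophilic catalyst present that could add to the enoate and isomerise the Z-alkene.

Step 13
Reactants: 18 1-[(2R,3R)-3-hydroxy-2-(prop-1-en-2-yl)-2,3-dihydrobenzofuran-5-yl]ethanone; 25 (Z)-2-(acetoxymethyl)but-2-enoic acid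
Product: 27 (2R,3S)-5-acetyl-2-(prop-1-en-2-yl)-2,3-dihydrobenzofuran-3-yl (Z)-2-(acetoxymethyl)but-2-enoate, via alkoxyphosphonium carboxylate 26 (not isolated)
Conditions: PPh3, DIAD, toluene, −20 → 0 °C (betaine pre-formed, then 25, then 18)
Reagents that add atoms: none
Why: Mitsunobu esterification, in which the carboxylate displaces the C3 alkoxyphosphonium group by SN2 with inversion (3R → 3S, cis → trans) from the face bearing only the C2–H; the carboxyl carbon is never activated, so the Z-alkene and the allylic acetate should persist, and the 5-acetyl group para to O1 disfavours ionisation at C3.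

**Compound list**

1 | 5-acetylsalicylaldehyde (5-acetyl-2-hydroxybenzaldehyde) | CC(=O)c1ccc(O)c(C=O)c1 | starting material
2 | methyl bromoacetate | COC(=O)CBr | starting material
3 | methyl 2-(4-acetyl-2-formylphenoxy)acetate | COC(=O)COc1ccc(C(C)=O)cc1C=O | intermediate (not isolated)
4 | methyl 5-acetyl-3-hydroxy-2,3-dihydrobenzofuran-2-carboxylate (stereoisomer mixture) | COC(=O)C1Oc2ccc(C(C)=O)cc2C1O | intermediate (not isolated)
5 | methyl 5-acetylbenzofuran-2-carboxylate | COC(=O)c1cc2cc(C(C)=O)ccc2o1 | intermediate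
6 | methyl 5-(2-methyl-1,3-dioxolan-2-yl)benzofuran-2-carboxylate | COC(=O)c1cc2cc(C3(C)OCCO3)ccc2o1 | intermediate
7 | bis(pinacolato)diboron | CC1(C)OB(OC1(C)C)B1OC(C)(C)C(C)(C)O1 | starting material
8 | O-bound copper enolate of 9, 3R (ligand omitted) | COC(O[Cu])=C1Oc2ccc(C3(C)OCCO3)cc2[C@H]1B1OC(C)(C)C(C)(C)O1 | intermediate (not isolated)
9 | methyl (2S,3R)-5-(2-methyl-1,3-dioxolan-2-yl)-3-(4,4,5,5-tetramethyl-1,3,2-dioxaborolan-2-yl)-2,3-dihydrobenzofuran-2-carboxylate (cis) | COC(=O)[C@H]1Oc2ccc(C3(C)OCCO3)cc2[C@H]1B1OC(C)(C)C(C)(C)O1 | intermediate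
10 | methyl (2S,3R)-5-(2-methyl-1,3-dioxolan-2-yl)-3-[(4,4,5,5-tetramethyl-1,3,2-dioxaborolan-2-yl)oxy]-2,3-dihydrobenzofuran-2-carboxylate (borate ester) | COC(=O)[C@H]1Oc2ccc(C3(C)OCCO3)cc2[C@H]1OB1OC(C)(C)C(C)(C)O1 | intermediate (not isolated)
11 | methyl (2S,3R)-3-hydroxy-5-(2-methyl-1,3-dioxolan-2-yl)-2,3-dihydrobenzofuran-2-carboxylate (cis) | COC(=O)[C@H]1Oc2ccc(C3(C)OCCO3)cc2[C@H]1O | intermediate
12 | methyl (2S,3R)-5-(2-methyl-1,3-dioxolan-2-yl)-3-(triethylsilyloxy)-2,3-dihydrobenzofuran-2-carboxylate | COC(=O)[C@H]1Oc2ccc(C3(C)OCCO3)cc2[C@H]1O[Si](CC)(CC)CC | intermediate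
13 | 1-[(2S,3R)-5-(2-methyl-1,3-dioxolan-2-yl)-3-(triethylsilyloxy)-2,3-dihydrobenzofuran-2-yl]ethanone | CC(=O)[C@H]1Oc2ccc(C3(C)OCCO3)cc2[C@H]1O[Si](CC)(CC)CC | intermediate (not isolated)
14 | 2-[(2S,3R)-5-(2-methyl-1,3-dioxolan-2-yl)-3-(triethylsilyloxy)-2,3-dihydrobenzofuran-2-yl]propan-2-ol | CC(C)(O)[C@H]1Oc2ccc(C3(C)OCCO3)cc2[C@H]1O[Si](CC)(CC)CC | intermediate
15 | 2-[(2S,3R)-5-(2-methyl-1,3-dioxolan-2-yl)-3-(triethylsilyloxy)-2,3-dihydrobenzofuran-2-yl]propan-2-yl methanesulfonate | CC(C)(OS(C)(=O)=O)[C@H]1Oc2ccc(C3(C)OCCO3)cc2[C@H]1O[Si](CC)(CC)CC | intermediate (not isolated)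
16 | triethyl{[(2R,3R)-5-(2-methyl-1,3-dioxolan-2-yl)-2-(prop-1-en-2-yl)-2,3-dihydrobenzofuran-3-yl]oxy}silane | C=C(C)[C@H]1Oc2ccc(C3(C)OCCO3)cc2[C@H]1O[Si](CC)(CC)CC | intermediate
17 | 1-[(2R,3R)-2-(prop-1-en-2-yl)-3-(triethylsilyloxy)-2,3-dihydrobenzofuran-5-yl]ethanone | C=C(C)[C@H]1Oc2ccc(C(C)=O)cc2[C@H]1O[Si](CC)(CC)CC | intermediate (not isolated)
18 | 1-[(2R,3R)-3-hydroxy-2-(prop-1-en-2-yl)-2,3-dihydrobenzofuran-5-yl]ethanone (cis) | C=C(C)[C@H]1Oc2ccc(C(C)=O)cc2[C@H]1O | intermediate
19 | (E)-but-2-enal (crotonaldehyde) | C/C=C/C=O | starting material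
20 | (Z)-2-iodobut-2-enal | C/C=C(\I)C=O | intermediate
21 | (Z)-2-iodobut-2-en-1-ol | C/C=C(\I)CO | intermediate
22 | lithium (E)-2-lithiobut-2-en-1-olate (lithium cis to methyl) | C/C=C(\[Li])CO[Li] | intermediate (not isolated)
23 | (Z)-2-(hydroxymethyl)but-2-enoic acid | C/C=C(\C(=O)O)CO | intermediate
24 | acetic (Z)-2-(acetoxymethyl)but-2-enoic anhydride | C/C=C(\C(=O)OC(C)=O)COC(C)=O | intermediate (not isolated)
25 | (Z)-2-(acetoxymethyl)but-2-enoic acid | C/C=C(\C(=O)O)COC(C)=O | intermediate
26 | [(2R,3R)-5-acetyl-2-(prop-1-en-2-yl)-2,3-dihydrobenzofuran-3-yl]oxytriphenylphosphonium (Z)-2-(acetoxymethyl)but-2-enoate | C=C(C)[C@H]1Oc2ccc(C(C)=O)cc2[C@H]1O[P+](c1ccccc1)(c1ccccc1)c1ccccc1.C/C=C(\C(=O)[O-])COC(C)=O | intermediate (not isolated)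
27 | (2R,3S)-5-acetyl-2-(prop-1-en-2-yl)-2,3-dihydrobenzofuran-3-yl (Z)-2-(acetoxymethyl)but-2-enoate (trans) | C=C(C)[C@H]1Oc2ccc(C(C)=O)cc2[C@@H]1OC(=O)/C(=C\C)COC(C)=O | target

**Count**

Total steps: 13. Longest linear sequence: 9 steps (steps 1–8 and 13); the acid 25 is made in 4 steps (9–12).

**Steps most likely to fail**

1. Step 3. The copper boryl species may fail to insert into the aromatic C2=C3 bond, facial discrimination at C3 may be low, or C2 may be protonated on the wrong face or epimerised by alkoxide afterwards. The fallback uses known chemistry and sets out from 2 together with purchasable methyl 5-acetyl-2-hydroxybenzoate F1. Williamson alkylation (K2CO3, acetone, reflux) should give methyl 5-acetyl-2-(2-methoxy-2-oxoethoxy)benzoate F2. Ketalisation as in step 2 should give methyl 2-(2-methoxy-2-oxoethoxy)-5-(2-methyl-1,3-dioxolan-2-yl)benzoate F3. Dieckmann condensation (KOtBu, THF, 0 °C) should give methyl 3-hydroxy-5-(2-methyl-1,3-dioxolan-2-yl)benzofuran-2-carboxylate F4, the enol form of the 3-oxo ester. Noyori–Ikariya asymmetric transfer hydrogenation with dynamic kinetic resolution (RuCl(p-cymene)[(S,S)-TsDPEN], HCO2H/Et3N 1:1, DMF, rt; catalyst enantiomer chosen to give 3R) reduces the keto tautomer while C2 racemises. This should give the cis hydroxy ester and return to the route at 11.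

2. Step 13. The activated C3 oxygen may be lost by E2 elimination with the anti C2–H, re-aromatising ring B; ionisation at C3 may erode the inversion; or PPh3 may attack the allylic acetate of 25. The fallback removes the inversion altogether and sets out from 6. Step 3 is run with the mirror-image ligand to give methyl (2R,3S)-5-(2-methyl-1,3-dioxolan-2-yl)-3-(4,4,5,5-tetramethyl-1,3,2-dioxaborolan-2-yl)-2,3-dihydrobenzofuran-2-carboxylate F5. DBU in THF equilibrates C2 through the ester enolate, which has no leaving group β to it, and should give the trans (2S,3S) boronate F6. The conditions of steps 4 to 8 should then give in turn the trans (2S,3S) hydroxy ester F7, its triethylsilyl ether F8, the (2S,3S) tertiary carbinol F9, the (2R,3S) isopropenyl silyl ether F10 and 1-[(2R,3S)-3-hydroxy-2-(prop-1-en-2-yl)-2,3-dihydrobenzofuran-5-yl]ethanone F11. F11 is acylated with retention by 25 under Yamaguchi conditions (2,4,6-trichlorobenzoyl chloride, Et3N, toluene, 60 °C, no DMAP), returning to the route at 27.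

3. Step 6. The ester or ketone 13 may be enolised at C2, followed by E1cB loss of triethylsilanolate (aromatisation to a benzofuran) or C2 epimerisation. The fallback sets out from 11, where the C3 oxygen is a magnesium alkoxide during the addition and cannot leave. Excess MeMgBr/CeCl3 (THF, −78 → 0 °C) should give (2S,3R)-2-(2-hydroxypropan-2-yl)-5-(2-methyl-1,3-dioxolan-2-yl)-2,3-dihydrobenzofuran-3-ol F12. TESCl/imidazole (DMF, 0 °C) then silylates only the secondary benzylic hydroxyl, returning to the route at 14.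

**Further compounds**

F1 | step 3 | methyl 5-acetyl-2-hydroxybenzoate | COC(=O)c1cc(C(C)=O)ccc1O
F2 | step 3 | methyl 5-acetyl-2-(2-methoxy-2-oxoethoxy)benzoate | COC(=O)COc1ccc(C(C)=O)cc1C(=O)OC
F3 | step 3 | methyl 2-(2-methoxy-2-oxoethoxy)-5-(2-methyl-1,3-dioxolan-2-yl)benzoate | COC(=O)COc1ccc(C2(C)OCCO2)cc1C(=O)OC
F4 | step 3 | methyl 3-hydroxy-5-(2-methyl-1,3-dioxolan-2-yl)benzofuran-2-carboxylate | COC(=O)c1oc2ccc(C3(C)OCCO3)cc2c1O
F5 | step 13 | methyl (2R,3S)-5-(2-methyl-1,3-dioxolan-2-yl)-3-(4,4,5,5-tetramethyl-1,3,2-dioxaborolan-2-yl)-2,3-dihydrobenzofuran-2-carboxylate | COC(=O)[C@@H]1Oc2ccc(C3(C)OCCO3)cc2[C@@H]1B1OC(C)(C)C(C)(C)O1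
F6 | step 13 | methyl (2S,3S)-5-(2-methyl-1,3-dioxolan-2-yl)-3-(4,4,5,5-tetramethyl-1,3,2-dioxaborolan-2-yl)-2,3-dihydrobenzofuran-2-carboxylate | COC(=O)[C@H]1Oc2ccc(C3(C)OCCO3)cc2[C@@H]1B1OC(C)(C)C(C)(C)O1
F7 | step 13 | methyl (2S,3S)-3-hydroxy-5-(2-methyl-1,3-dioxolan-2-yl)-2,3-dihydrobenzofuran-2-carboxylate | COC(=O)[C@H]1Oc2ccc(C3(C)OCCO3)cc2[C@@H]1O
F8 | step 13 | methyl (2S,3S)-5-(2-methyl-1,3-dioxolan-2-yl)-3-(triethylsilyloxy)-2,3-dihydrobenzofuran-2-carboxylate | COC(=O)[C@H]1Oc2ccc(C3(C)OCCO3)cc2[C@@H]1O[Si](CC)(CC)CC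
F9 | step 13 | 2-[(2S,3S)-5-(2-methyl-1,3-dioxolan-2-yl)-3-(triethylsilyloxy)-2,3-dihydrobenzofuran-2-yl]propan-2-ol | CC(C)(O)[C@H]1Oc2ccc(C3(C)OCCO3)cc2[C@@H]1O[Si](CC)(CC)CC
F10 | step 13 | triethyl{[(2R,3S)-5-(2-methyl-1,3-dioxolan-2-yl)-2-(prop-1-en-2-yl)-2,3-dihydrobenzofuran-3-yl]oxy}silane | C=C(C)[C@H]1Oc2ccc(C3(C)OCCO3)cc2[C@@H]1O[Si](CC)(CC)CC
F11 | step 13 | 1-[(2R,3S)-3-hydroxy-2-(prop-1-en-2-yl)-2,3-dihydrobenzofuran-5-yl]ethanone | C=C(C)[C@H]1Oc2ccc(C(C)=O)cc2[C@@H]1O
F12 | step 6 | (2S,3R)-2-(2-hydroxypropan-2-yl)-5-(2-methyl-1,3-dioxolan-2-yl)-2,3-dihydrobenzofuran-3-ol | CC(C)(O)[C@H]1Oc2ccc(C3(C)OCCO3)cc2[C@H]1O
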